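The vessel is closed and stirred, and the catalyst in it goes round a loop: I want to know how much of the charged partner passes through that loop before something else takes it.

common to all: starting material 20 mM; free catalyst 2.2 mM
- west: second substrate 10 mM; partner 11 mM; temperature 20 °C; run made earlier
- beta: second substrate 10.0 mM; partner 22.0 mM; temperature 20 °C; time 15 min
- theta: second substrate 10.0 mM; partner 22.0 mM; temperature 35 °C; time 15 min
- delta: second substrate 10.0 mM; partner 22.0 mM; temperature 50 °C; time 15 min

west run (percent of the starting material charged)

| time / min | starting material / % | catalyst intermediate A / % | target / % |
|---|---|---|---|
| 0.200 | 96.2 | 0.8 | 5.3 |
| 0.667 | 85.8 | 1.3 | 13.7 |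
| 1.00 | 79.5 | 0 | 17.8 |
| 1.50 | 74.6 | 0.8 | 26.4 |
| 2.50 | 64.7 | 3.7 | 31.4 |
| 3.00 | 62.9 | 4.9 | 33.6 |

(standard deviation of a reading: 1 percentage point)

- the earlier runs do not show what temperature does; that part of a forecast is a guess

- which of these there is most of at the end, counted by the starting material in it, beta (starting material / target / catalyst intermediate A)
- which of these there is most of at the end, counted by the starting material in it, theta (starting material / target / catalyst intermediate A)
- which of these there is most of at the end, counted by the starting material in it, delta (starting material / target / catalyst intermediate A)
- final amount of the leader among these, as a percentage of the starting material charged, in beta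
- final amount of the leader among these, as a percentage of the starting material charged, in theta
- final amount of the leader among these, as a percentage of the starting material charged, in delta

The fastest rung of my ladder is one turn of the catalyst. From the first reading of the west run, the target appears at a pace that matches the catalyst charge in about 0.415 min.

The next rung is the life of the partner. I take catalyst intermediate A to turn over with partner, and in the west run it stays low at first and then climbs from 0.8 % to 4.9 % as the target slows, so I read the partner's end near 3.00 min. That makes the partner the limiting reagent, and I expect A to fill as a store once the partner stops, a store which the catalyst charge caps at 11.0 % of the starting material.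

The slowest rung is the asked 15 min, far longer than that life, so I expect the end state to stand still once the partner has stopped. What stands there is the result of a race on the middle rung. To reckon it I freeze the catalyst's draw r at a constant value while partner lasts, and let partner also be lost in first order with constant k:

dc(partner)/dt = −r − k·c(partner)

target made / partner charged = ln(1 + x)/x

The west run's last target reading is a share of 0.611 of its partner, and solving the second line gives 1.51. This x is the race number: k times the partner charged, divided by r.

Beta has twice the west partner, so its race number doubles and I reckon the target at 50.7 %, which is more than the 38.3 % of starting material left beside a full A. The target keeps the lead while it stays above 44.5 %. No earlier run shows heat, so I guess that x grows in theta and delta, and I leave their leaders open.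

The forecast, by contrast, puts the target ahead in beta at 49 %, in theta at 48.5 % and in delta at 46 %, with the remark that “Heat should only speed this up”.

The flask gives target at 50.3 % in beta, starting material at 49.3 % in theta and starting material at 59.4 % in delta.

    partner → decomposed reagent (k = 0.380 /min, Ea = 80.0 kJ/mol)
    starting material + free catalyst ⇌ catalyst intermediate A (K = 8900 /M, k = 140 /M/min, Ea = 49.0 kJ/mol, ΔH = −33.0 kJ/mol)
    partner + catalyst intermediate A → free catalyst + target (k = 3100 /M/min, Ea = 41.0 kJ/mol)
    partner + catalyst intermediate B → free catalyst + second product (k = 100 /M/min, Ea = 56.0 kJ/mol)
    second substrate + free catalyst ⇌ catalyst intermediate B (K = 150 /M, k = 82.0 /M/min, Ea = 44.0 kJ/mol, ΔH = −44.0 kJ/mol)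
    (constants at 20 °C)

In theta the partner stands at 0 %, with 13.3 mM as decomposed reagent, more than the 8.01 mM as target, and that target share of 0.364 makes the race number 4.85, higher than the 3.02 I reckoned for beta. A neighbour of theta is charged with 8.8 mM of free catalyst, so theta has a quarter of its catalyst, the race number falls to 1.21, the rule gives 72.0 % of target, and that neighbour holds 67.4 %.

Readings and results were generated by integration for substances that don't exist.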